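**Retrosynthetic overview**

1. Target 19 ⇐ diketone 18 (both C3 carbonyls reduced from the β face) ⇐ bis-ketal 17 ⇐ C7' ketone 16 (Wolff–Kishner).
2. C12–C9' disconnection: 16 ⇐ diene 13 + enone 10. The terminal C11=C12 vinyl group of 13 is hydrozirconated and the C12 alkylcopper adds 1,4 to C9' of 10; this sets C9', and C8' then equilibrates next to the C7' carbonyl.
3. 13 ⇐ the same enone 10 (vinyl cuprate to C9, C7 enol triflate, reduction to the C7=C8 alkene): the target is enone 10 + C2 + enone 10.
4. 10 ⇐ enone 6 (cuprate methylation at C10 gives the cis ring fusion; C8 triflate to methyl; allylic oxidation at C7) ⇐ 6-methoxy-2-tetralone 1 (gem-dimethylation, ketal, Birch reduction, asymmetric isomerization setting C5). No carbocycle is closed: ring A is the saturated ring of the tetralone and ring B its anisole ring; only the dioxolanes are formed and later opened.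
5. Enabling feature: in the cis-fused bicycle, C4 is axial on ring B at C5 and its α-methyl lies under ring B, syn-axial to C9 and C10. The β-carbon C9' of the enone unit C7'(=O)–C8'(CH3)=C9'H (and C10 of the C8(=O)–C9=C10 enone earlier) is therefore open only on the β face, the face of H5 and the C10 methyl. The C7' carbonyl lets the C8' methyl settle equatorial.

Key step: step 10

Remark on configuration: the target as written has both decalins cis-fused (H5 and the C10 methyl on the same face), the C9 substituent on that face and the C3 hydroxyl on the other, i.e. (3R,5S,9S,10R,3'R,5'S,8'R,9'S,10'R); the route is built for exactly this array.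

Remark on names: each bicyclic half carries terpenoid numbering (ring A = C1–C5 and C10, ring B = C5–C10, oxygen on C3, gem-dimethyl on C4, angular methyl on C10, bridge C9–C11–C12–C9'; primes mark the saturated half); α/β as in terpenoid drawings (ring A left, C10 above C5, β toward the viewer), so the C10 methyl is β.

**Route**

Step 1
Reactants: 1 6-methoxy-2-tetralone
Product: 2 6-methoxy-1,1-dimethyl-2-tetralone
Conditions: NaH, MeI, THF, 0 °C to rt
Reagents that add atoms: iodomethane (CI)
Why: Double enolate C-alkylation should take place at the benzylic, more acidic C1 of the 2-tetralone, giving the future C4 gem-dimethyl group without a stereocenter.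

Step 2
Reactants: 2 6-methoxy-1,1-dimethyl-2-tetralone
Product: 3 ethylene ketal of 2
Conditions: HOCH2CH2OH, TsOH (cat.), benzene, reflux, Dean–Stark
Reagents that add atoms: ethylene glycol (OCCO)
Why: Acid-catalysed ketalisation with azeotropic removal of water masks the future C3 carbonyl against the Birch reduction and all organometallic steps.

Step 3
Reactants: 3 ethylene ketal of 2
Product: 5 β,γ-unsaturated ketone (C8=O, tetrasubstituted C5=C10), via Birch enol ether 4 (not isolated)
Conditions: Li, NH3(l), t-BuOH, THF, −33 °C; NH4Cl; then (CO2H)2, MeOH/H2O, rt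
Reagents that add atoms: water (O)
Why: Birch reduction of the anisole ring should give the 1-methoxy-1,4-diene that keeps the ring-fusion alkene, and mild oxalic acid hydrolysis of the enol ether stops at the β,γ-unsaturated ketone without opening the dioxolane.

Step 4
Reactants: 5 β,γ-unsaturated ketone
Product: 6 (4aS)-6,6-ethylenedioxy-5,5-dimethyl-4,4a,5,6,7,8-hexahydronaphthalen-2(3H)-one (terpenoid numbering: C8=O, C9=C10, 5S)
Conditions: 9-amino-9-deoxy-epi-cinchona primary amine (10 mol %, the pseudo-enantiomer that gives 5S), CF3CO2H (20 mol %), toluene, rt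
Reagents that add atoms: none
Why: Amine-catalysed asymmetric olefin isomerization through a dienamine, in which the chiral ammonium protonates the γ-carbon C5 on one face and hydrolysis releases the conjugated enone, sets C5, the only stereocenter of the route that is controlled by a reagent.

Step 5
Reactants: 6 (4aS)-enone
Product: 8 3,3-ethylenedioxy-4,4,10β-trimethyl-5β-decal-8-en-8-yl trifluoromethanesulfonate (C8=C9), via lithium enolate 7 (not isolated)
Conditions: Me2CuLi, Et2O, 0 °C; then N-(5-chloropyridin-2-yl)bis(trifluoromethanesulfonyl)imide, THF, −78 °C to rt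
Reagents that add atoms: lithium dimethylcuprate ([Li+].C[Cu-]C); N-(5-chloropyridin-2-yl)bis(trifluoromethanesulfonyl)imide (Clc1ccc(nc1)N(S(=O)(=O)C(F)(F)F)S(=O)(=O)C(F)(F)F)
Why: Cuprate conjugate addition should deliver the methyl to C10 on the face of H5, because the other face is blocked by the axial methyl on C4 (cis-selective angular methylation of an octalone), and O-sulfonylation of the regiodefined enolate fixes the C8=C9 enol triflate.

Step 6
Reactants: 8 enol triflate
Product: 9 3,3-ethylenedioxy-4,4,8,10β-tetramethyl-5β-decal-8-ene (C8=C9)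
Conditions: MeMgBr, Fe(acac)3 (5 mol %), THF/NMP, −30 to 0 °C
Reagents that add atoms: methylmagnesium bromide (C[Mg]Br)
Why: Iron-catalysed Kumada-type cross-coupling of the alkenyl triflate replaces OTf by CH3 without moving the double bond, and the ketal is inert at this temperature.

Step 7
Reactants: 9 trisubstituted alkene
Product: 10 3,3-ethylenedioxy-4,4,8,10β-tetramethyl-5β-decal-8-en-7-one (C7=O, C8=C9)
Conditions: dirhodium tetrakis(caprolactamate), Rh2(C6H10NO)4 (1 mol %), t-BuOOH, K2CO3, CH2Cl2, rt
Reagents that add atoms: tert-butyl hydroperoxide (CC(C)(C)OO)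
Why: Radical allylic C–H oxidation should occur at C7, the only ring allylic CH2 (C9 is flanked by the quaternary C10), and the mixed peroxide collapses to the enone.

Step 8
Reactants: 10 enone
Product: 12 9β-vinyl-3,3-ethylenedioxy-4,4,8,10β-tetramethyl-5β-decal-7-en-7-yl trifluoromethanesulfonate (C7=C8), via lithium enolate 11 (not isolated)
Conditions: (CH2=CH)2CuLi, Et2O/THF, −78 to −20 °C; then N-(5-chloropyridin-2-yl)bis(trifluoromethanesulfonyl)imide, −78 °C to rt
Reagents that add atoms: lithium divinylcuprate ([Li+].C=C[Cu-]C=C); N-(5-chloropyridin-2-yl)bis(trifluoromethanesulfonyl)imide (Clc1ccc(nc1)N(S(=O)(=O)C(F)(F)F)S(=O)(=O)C(F)(F)F)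
Why: Cuprate conjugate addition should place the vinyl group on C9 from the β face (the α face of C9 is covered by C4 and its axial methyl), setting C9, and the tetrasubstituted enolate is trapped on oxygen as the C7=C8 enol triflate.

Step 9
Reactants: 12 dienyl triflate
Product: 13 9β-vinyl-3,3-ethylenedioxy-4,4,8,10β-tetramethyl-5β-decal-7-ene
Conditions: Pd(OAc)2 (5 mol %), PPh3, HCO2H, Bu3N, DMF, 60 °C
Reagents that add atoms: none
Why: Palladium-catalysed formate reduction of the alkenyl triflate (oxidative addition, decarboxylation of formate to a palladium hydride, reductive elimination) should give the C7=C8 alkene in place and leave the terminal vinyl group untouched.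

Step 10
Reactants: 13 vinyl diene (1.3 equiv); 10 enone
Product: 16 3,3:3',3'-bis(ethylenedioxy) C7' ketone (left half 7-ene; right half 7'-oxo, 8'α-methyl, 9'β-alkyl; bridge C9–CH2–CH2–C9'), via alkylzirconocene chloride 14 (not isolated), via trimethylsilyl enol ether 15 (not isolated)
Conditions: Cp2Zr(H)Cl, THF, rt; then 10, CuBr·SMe2 (10 mol %), TMSCl, THF, rt to 40 °C; then K2CO3, MeOH, rt
Reagents that add atoms: none
Why: Hydrozirconation adds Zr–H across the terminal vinyl group only (anti-Markovnikov; the trisubstituted C7=C8 is inert), transmetalation gives a C12 alkylcopper that adds 1,4 to enone 10, TMSCl silylates the enolate and returns the copper salt, and methanolysis with K2CO3 frees the ketone. The closest known reaction type is the copper-catalysed conjugate addition of alkylzirconocenes, made by hydrozirconation of terminal alkenes, to cyclic enones. No ring is closed. C9' is controlled by the substrate: in the cis-fused enone the α face of C9' is covered by C4' and its axial methyl, so the copper reagent should bond on the β face, cis to the C10' methyl and H5'; C8' is set under thermodynamic control, the methyl next to the C7' carbonyl equilibrating to the equatorial position trans to the new chain. The step needs chemoselectivity (terminal against trisubstituted alkene, 1,4 against 1,2 addition) and β-face selectivity; the first is secured by the steric demand of Cp2Zr(H)Cl and the soft alkylcopper, the second by the C4' gem-dimethyl group, and because both partners come from the same enantiomer of 10 no mismatched pairing can arise.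

Step 11
Reactants: 16 C7' ketone
Product: 17 3,3:3',3'-bis(ethylenedioxy) derivative of the target skeleton (C7' now CH2)
Conditions: N2H4·H2O, KOH, diethylene glycol, 130 then 200 °C
Reagents that add atoms: none
Why: Wolff–Kishner reduction removes the C7' carbonyl through the hydrazone anion, the ketals and the trisubstituted alkene are stable to hot alkali, and C8' keeps its equatorial methyl because that is already the stable epimer.

Step 12
Reactants: 17 bis-ketal
Product: 18 3,3'-diketone
Conditions: 2 M HCl, THF, rt
Reagents that add atoms: water (O)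
Why: Acid-catalysed ketal hydrolysis frees both C3 carbonyls under conditions too mild to move the trisubstituted alkene.

Step 13
Reactants: 18 3,3'-diketone
Product: 19 target diol, (3R,5S,9S,10R,3'R,5'S,8'R,9'S,10'R)
Conditions: NaBH4, MeOH/CH2Cl2, 0 °C
Reagents that add atoms: none
Why: Hydride reduction of each C3 carbonyl should occur by axial attack from the convex β face (the α face carries the axial C4 methyl and ring B), giving both equatorial 3α-alcohols (3R and 3'R).

**Compound list**

1 | 6-methoxy-3,4-dihydronaphthalen-2(1H)-one (6-methoxy-2-tetralone) | COc1ccc2c(c1)CCC(=O)C2 | starting material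
2 | 6-methoxy-1,1-dimethyl-3,4-dihydronaphthalen-2(1H)-one | COc1ccc2c(c1)CCC(=O)C2(C)C | intermediate
3 | 6'-methoxy-1',1'-dimethyl-3',4'-dihydro-1'H-spiro[1,3-dioxolane-2,2'-naphthalene] (ethylene ketal of 2) | COc1ccc2c(c1)CCC1(OCCO1)C2(C)C | intermediate
4 | Birch enol ether, not isolated: 6'-methoxy-1',1'-dimethyl-3',4',5',8'-tetrahydro-1'H-spiro[1,3-dioxolane-2,2'-naphthalene] (enol ether C7=C8, alkene C5=C10) | COC1=CCC2=C(C1)CCC1(OCCO1)C2(C)C | intermediate
5 | 6,6-ethylenedioxy-5,5-dimethyl-3,4,5,6,7,8-hexahydronaphthalen-2(1H)-one (C8=O, C5=C10) | O=C1CCC2=C(C1)CCC1(OCCO1)C2(C)C | intermediate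
6 | (4aS)-6,6-ethylenedioxy-5,5-dimethyl-4,4a,5,6,7,8-hexahydronaphthalen-2(3H)-one (C8=O, C9=C10, 5S) | O=C1CC[C@H]2C(=C1)CCC1(OCCO1)C2(C)C | intermediate
7 | lithium enolate, not isolated: C8(OLi)=C9 enolate of 3,3-ethylenedioxy-4,4,10β-trimethyl-5β-decalin-8-one | [Li+].[O-]C1=C[C@@]2(C)CCC3(OCCO3)C(C)(C)[C@H]2CC1 | intermediate
8 | 3,3-ethylenedioxy-4,4,10β-trimethyl-5β-decal-8-en-8-yl trifluoromethanesulfonate | FC(F)(F)S(=O)(=O)OC1=C[C@@]2(C)CCC3(OCCO3)C(C)(C)[C@H]2CC1 | intermediate
9 | 3,3-ethylenedioxy-4,4,8,10β-tetramethyl-5β-decal-8-ene | CC1=C[C@@]2(C)CCC3(OCCO3)C(C)(C)[C@H]2CC1 | intermediate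
10 | 3,3-ethylenedioxy-4,4,8,10β-tetramethyl-5β-decal-8-en-7-one | CC1=C[C@@]2(C)CCC3(OCCO3)C(C)(C)[C@H]2CC1=O | intermediate
11 | lithium enolate, not isolated: C7(OLi)=C8 enolate of 9β-vinyl-3,3-ethylenedioxy-4,4,8,10β-tetramethyl-5β-decalin-7-one | [Li+].[O-]C1=C(C)[C@H](C=C)[C@@]2(C)CCC3(OCCO3)C(C)(C)[C@H]2C1 | intermediate
12 | 9β-vinyl-3,3-ethylenedioxy-4,4,8,10β-tetramethyl-5β-decal-7-en-7-yl trifluoromethanesulfonate | FC(F)(F)S(=O)(=O)OC1=C(C)[C@H](C=C)[C@@]2(C)CCC3(OCCO3)C(C)(C)[C@H]2C1 | intermediate
13 | 9β-vinyl-3,3-ethylenedioxy-4,4,8,10β-tetramethyl-5β-decal-7-ene | CC1=CC[C@@H]2C(C)(C)C3(OCCO3)CC[C@]2(C)[C@H]1C=C | intermediate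
14 | alkylzirconocene chloride, not isolated: chlorobis(cyclopentadienyl)zirconium bound to C12 of the hydrometalated 13 (cyclopentadienyl rings drawn σ-bonded) | CC1=CC[C@@H]2C(C)(C)C3(OCCO3)CC[C@]2(C)[C@H]1CC[Zr](Cl)(C1C=CC=C1)C1C=CC=C1 | intermediate
15 | trimethylsilyl enol ether, not isolated: C7'(OSiMe3)=C8' enol ether of 16 | CC1=CC[C@@H]2C(C)(C)C3(OCCO3)CC[C@]2(C)[C@H]1CC[C@H]1C(C)=C(O[Si](C)(C)C)C[C@@H]2C(C)(C)C3(OCCO3)CC[C@@]21C | intermediate
16 | 3,3:3',3'-bis(ethylenedioxy) C7' ketone (8'α-methyl, 9'β-alkyl) | CC1=CC[C@@H]2C(C)(C)C3(OCCO3)CC[C@]2(C)[C@H]1CC[C@H]1[C@H](C)C(=O)C[C@@H]2C(C)(C)C3(OCCO3)CC[C@@]21C | intermediate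
17 | 3,3:3',3'-bis(ethylenedioxy) derivative of the target skeleton | CC1=CC[C@@H]2C(C)(C)C3(OCCO3)CC[C@]2(C)[C@H]1CC[C@H]1[C@H](C)CC[C@@H]2C(C)(C)C3(OCCO3)CC[C@@]21C | intermediate
18 | 3,3'-diketone of the target skeleton | CC1=CC[C@@H]2C(C)(C)C(=O)CC[C@]2(C)[C@H]1CC[C@H]1[C@H](C)CC[C@@H]2C(C)(C)C(=O)CC[C@@]21C | intermediate
19 | (2R,4aR,5S,8aS)-5-{2-[(1S,2R,4aS,6R,8aR)-6-hydroxy-2,5,5,8a-tetramethyldecahydronaphthalen-1-yl]ethyl}-1,1,4a,6-tetramethyl-1,2,3,4,4a,5,8,8a-octahydronaphthalen-2-ol | CC1=CC[C@@H]2C(C)(C)[C@H](O)CC[C@]2(C)[C@H]1CC[C@H]1[C@H](C)CC[C@@H]2C(C)(C)[C@H](O)CC[C@@]21C | target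

**Summary**

Total step count: 13.
Longest linear sequence: 13 steps (1 to 19; the sequence is linear because diene 13 is made from enone 10, which is also its coupling partner).

**Steps most likely to fail**

Step 10 (key step). The primary alkylcopper may add too slowly to the α-methylated enone whose β-carbon sits next to a quaternary centre, so that protonolysis of the alkylmetal and recovery of 10 take over. The fallback replaces the organometallic addition by a radical one; it sets out from 13 and returns at 16. Hydroboration of the vinyl group of 13 with 9-BBN in THF and oxidative work-up (H2O2, NaOH) should give the primary alcohol F1. An Appel reaction (I2, PPh3, imidazole, CH2Cl2) converts it into the primary iodide F2. Giese addition of the C12 radical to 10 ((TMS)3SiH added slowly, AIBN, benzene, 80 °C), followed by K2CO3 in MeOH to equilibrate C8', then gives 16. The radical addition has an early transition state and is less sensitive to substitution at the β-carbon; the face of attack is the same.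

Step 4. Discrimination between the two faces in the γ-protonation may be poor because C5 is flanked by the quaternary C4, and 6 may lose optical purity through reversible dienamine formation. The fallback relays the configuration from a carbinol centre; it sets out from 2 and returns at 6. Corey–Bakshi–Shibata reduction of 2 ((S)-2-methyl-CBS-oxazaborolidine, BH3·SMe2, THF) should give the (R)-alcohol F3. Birch reduction (Li, NH3, t-BuOH) and treatment with aqueous HCl in MeOH lead to the hydroxy enone F4, whose C5 equilibrates through the dienol; the (3R,5S) isomer, with both ring A substituents equatorial, is separated and the other isomer is returned to the same acid. Dess–Martin oxidation gives the enedione F5. Ethylene glycol with TsOH then ketalises the saturated, non-conjugated C3 carbonyl in preference to the enone carbonyl and gives 6.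

Step 7. Hydrogen abstraction may occur at the C8 methyl group or at the dioxolane CH2, the allyl radical may be captured at C9 (transposed enone), and the product may be oxidised further. The fallback replaces radical C–H abstraction by a pericyclic hydroxylation followed by alcohol oxidation; it sets out from 9 and returns at 10. SeO2 (catalytic) with t-BuOOH in CH2Cl2 should hydroxylate, by ene reaction and [2,3]-shift, the CH2 on the more substituted alkene carbon and give the allylic alcohol F6 (C7–OH, C8=C9 retained, either C7 epimer). Dess–Martin oxidation then gives 10.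

**Further compounds**

F1 | step 10 | 2-(3,3-ethylenedioxy-4,4,8,10β-tetramethyl-5β-decal-7-en-9β-yl)ethanol | CC1=CC[C@@H]2C(C)(C)C3(OCCO3)CC[C@]2(C)[C@H]1CCO
F2 | step 10 | 9β-(2-iodoethyl)-3,3-ethylenedioxy-4,4,8,10β-tetramethyl-5β-decal-7-ene | CC1=CC[C@@H]2C(C)(C)C3(OCCO3)CC[C@]2(C)[C@H]1CCI
F3 | step 4 | (R)-6-methoxy-1,1-dimethyl-1,2,3,4-tetrahydronaphthalen-2-ol | COc1ccc2c(c1)CC[C@@H](O)C2(C)C
F4 | step 4 | (4aS,6R)-6-hydroxy-5,5-dimethyl-4,4a,5,6,7,8-hexahydronaphthalen-2(3H)-one | O=C1CC[C@H]2C(=C1)CC[C@@H](O)C2(C)C
F5 | step 4 | (4aS)-5,5-dimethyl-4,4a,7,8-tetrahydronaphthalene-2,6(3H,5H)-dione | O=C1CC[C@H]2C(=C1)CCC(=O)C2(C)C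
F6 | step 7 | 3,3-ethylenedioxy-4,4,8,10β-tetramethyl-5β-decal-8-en-7-ol (C7 epimers) | CC1=C[C@@]2(C)CCC3(OCCO3)C(C)(C)[C@H]2CC1O
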